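## Retrosynthetic overview

- The target is robinetinidol-(4α→2')-dihydrorobinetin. The last disconnection is the C4–C2' interflavanyl bond: a flavan-4-yl cation captured by ring B of dihydrorobinetin, so both halves come from one dihydroflavonol.
- The flavan-3,4-diol half is that same dihydroflavonol after reduction of the C4 ketone. C4 of the upper unit is set last, by substrate control (attack anti to the C3 hydroxyl).
- Key step: ring C of the dihydroflavonol is closed by C–O bond formation. A free 2'-hydroxychalcone undergoes catalytic asymmetric epoxidation and in-flask 6-endo phenol–epoxide closure (C3–O and O1–C2 bonds), which sets C2 and C3 of both units.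
- The chalcone comes from a Claisen–Schmidt condensation of two commercial benzyl ethers; the benzyl groups are removed by hydrogenolysis before the coupling.
- Ring order: ring C of the dihydroflavonol is the only ring made, and it serves as ring C of both units. Rings A and B are bought.

Assumption: compounds 1 and 2 are bought as such. The ligand PiPr2, 1,1'-(propane-1,3-diyl)bis{2-[(2,6-diisopropylphenyl)carbamoyl]piperidine 1-oxide}, is used as whichever enantiomer gives the (αR,βS)-epoxide; the first run shows the sense, and either hand is available from pipecolic acid.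

## Route

Step 1
Reactants: 1 1-[4-(benzyloxy)-2-hydroxyphenyl]ethan-1-one; 2 3,4,5-tris(benzyloxy)benzaldehyde
Product: 4 (E)-1-[4-(benzyloxy)-2-hydroxyphenyl]-3-[3,4,5-tris(benzyloxy)phenyl]prop-2-en-1-one (chalcone), via aldol adduct 3 (not isolated)
Conditions: KOH (50% aq, 6 equiv), EtOH–THF, rt, 36 h; then 1 M HCl to pH 4
Reagents that add atoms: none
Why: Claisen–Schmidt (crossed aldol) condensation, in which the methyl ketone enolate adds to the non-enolisable aldehyde and aldol 3 dehydrates by E1cB to the conjugated E-enone while the 2'-phenoxide is a spectator.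

Step 2
Reactants: 4 chalcone
Product: 6 (2R,3R)-7-(benzyloxy)-3-hydroxy-2-[3,4,5-tris(benzyloxy)phenyl]-2,3-dihydro-4H-chromen-4-one (tetra-O-benzyl dihydrorobinetin), via epoxy ketone 5 (not isolated)
Conditions: Sc(OTf)3 (10 mol%), PiPr2 (11 mol%, enantiomer chosen for the configuration of 5), 30% aq H2O2 (2 equiv), THF, 30 °C, 24 h, then 45 °C until 5 is consumed; recrystallise (EtOAc–hexane) to >99% ee
Reagents that add atoms: hydrogen peroxide, OO
Why: Proposed new method: the free 2'-hydroxychalcone binds the chiral Sc(OTf)3–N,N'-dioxide complex through its phenol and carbonyl oxygens (two-point binding, s-cis enone), scandium-bound hydroperoxide adds to Cβ on the open face and closes to the (αR,βS)-epoxy ketone 5, and the same Lewis acid then activates the epoxide for 6-endo attack of the neighbouring phenol at the benzylic carbon with inversion (new O1–C2 bond), so C3 keeps the Cα configuration and C2 is inverted to give the 2,3-trans (2R,3R) product; the closest known reactions are the Sc(OTf)3/N,N'-dioxide-catalysed H2O2 epoxidation (Weitz–Scheffer type) of chalcones without a free 2'-hydroxyl and the acid-mediated cyclisation of isolated 2'-hydroxychalcone epoxides (first half of the Algar–Flynn–Oyamada reaction), which have not been merged into one enantioselective catalytic step on an unprotected 2'-hydroxychalcone.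

Step 3
Reactants: 6 tetra-O-benzyl dihydrorobinetin
Product: 7 (2R,3R)-3,7-dihydroxy-2-(3,4,5-trihydroxyphenyl)-2,3-dihydro-4H-chromen-4-one ((+)-dihydrorobinetin)
Conditions: H2 (1 atm), 10% Pd/C, EtOAc–MeOH (1:1), rt
Reagents that add atoms: none
Why: Hydrogenolysis of the four aryl benzyl ethers over Pd/C is much faster than reduction of the aryl ketone or cleavage of the cyclic O1–C2 benzylic ether, so C2 and C3 are untouched (standard O-debenzylation).

Step 4
Reactants: 7 (+)-dihydrorobinetin (about one fifth of the batch)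
Product: 8 (2R,3S,4R)-2-(3,4,5-trihydroxyphenyl)-3,4-dihydro-2H-chromene-3,4,7-triol (leucorobinetinidin)
Conditions: NaBH4 (4 equiv), EtOH, 0 °C to rt, N2; aqueous work-up at pH 6, 0 °C
Reagents that add atoms: none
Why: Borohydride reduction of the C4 ketone, with axial hydride delivery giving mainly the all-equatorial 2,3-trans-3,4-trans diol (4R); C2 and C3 are not touched, and a 3,4-cis/trans mixture is acceptable because C4 is ionised in step 5.

Step 5
Reactants: 8 leucorobinetinidin (1 equiv); 7 (+)-dihydrorobinetin (4 equiv, excess recovered)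
Product: 10 (2R,3R)-3,7-dihydroxy-2-{2-[(2R,3S,4S)-3,7-dihydroxy-2-(3,4,5-trihydroxyphenyl)-3,4-dihydro-2H-chromen-4-yl]-3,4,5-trihydroxyphenyl}-2,3-dihydro-4H-chromen-4-one (target), via flavan-4-yl cation 9 (not isolated)
Conditions: 0.1 M HCl in H2O–dioxane (3:1), 8 added slowly to 7, rt, N2, 16 h; EtOAc extraction; Sephadex LH-20 (EtOH)
Reagents that add atoms: none
Why: Biomimetic Friedel–Crafts alkylation (flavan-3,4-diol/phenol condensation) in which acid ionises the benzylic C4–OH to the 7-hydroxyl-stabilised cation 9, which is trapped by the pyrogallol ring B of 7 at C2' (identical with C6', ortho and para to hydroxyls, while ring A of 7 is damped by the conjugated carbonyl) from the face anti to the C3 hydroxyl, setting 4S (3,4-trans, 4α) as the major isomer.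

## Compound list

1 | 1-[4-(benzyloxy)-2-hydroxyphenyl]ethan-1-one | CC(=O)c1ccc(OCc2ccccc2)cc1O | starting material
2 | 3,4,5-tris(benzyloxy)benzaldehyde | O=Cc1cc(OCc2ccccc2)c(OCc2ccccc2)c(OCc2ccccc2)c1 | starting material
3 | 1-[4-(benzyloxy)-2-hydroxyphenyl]-3-hydroxy-3-[3,4,5-tris(benzyloxy)phenyl]propan-1-one (racemic aldol adduct) | O=C(CC(O)c1cc(OCc2ccccc2)c(OCc2ccccc2)c(OCc2ccccc2)c1)c1ccc(OCc2ccccc2)cc1O | intermediate (not isolated)
4 | (E)-1-[4-(benzyloxy)-2-hydroxyphenyl]-3-[3,4,5-tris(benzyloxy)phenyl]prop-2-en-1-one | O=C(/C=C/c1cc(OCc2ccccc2)c(OCc2ccccc2)c(OCc2ccccc2)c1)c1ccc(OCc2ccccc2)cc1O | intermediate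
5 | [4-(benzyloxy)-2-hydroxyphenyl]{(2R,3S)-3-[3,4,5-tris(benzyloxy)phenyl]oxiran-2-yl}methanone (trans, αR,βS) | O=C(c1ccc(OCc2ccccc2)cc1O)[C@@H]1O[C@H]1c1cc(OCc2ccccc2)c(OCc2ccccc2)c(OCc2ccccc2)c1 | intermediate (not isolated)
6 | (2R,3R)-7-(benzyloxy)-3-hydroxy-2-[3,4,5-tris(benzyloxy)phenyl]-2,3-dihydro-4H-chromen-4-one | O=C1c2ccc(OCc3ccccc3)cc2O[C@H](c2cc(OCc3ccccc3)c(OCc3ccccc3)c(OCc3ccccc3)c2)[C@H]1O | intermediate
7 | (2R,3R)-3,7-dihydroxy-2-(3,4,5-trihydroxyphenyl)-2,3-dihydro-4H-chromen-4-one ((+)-dihydrorobinetin) | O=C1c2ccc(O)cc2O[C@H](c2cc(O)c(O)c(O)c2)[C@H]1O | intermediate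
8 | (2R,3S,4R)-2-(3,4,5-trihydroxyphenyl)-3,4-dihydro-2H-chromene-3,4,7-triol (leucorobinetinidin, 2,3-trans-3,4-trans) | O[C@@H]1c2ccc(O)cc2O[C@H](c2cc(O)c(O)c(O)c2)[C@H]1O | intermediate
9 | (2R,3S)-3,7-dihydroxy-2-(3,4,5-trihydroxyphenyl)-3,4-dihydro-2H-chromen-4-ylium (C4 cation, protonated ring A quinone methide) | [CH+]1c2ccc(O)cc2O[C@H](c2cc(O)c(O)c(O)c2)[C@H]1O | intermediate (not isolated)
10 | (2R,3R)-3,7-dihydroxy-2-{2-[(2R,3S,4S)-3,7-dihydroxy-2-(3,4,5-trihydroxyphenyl)-3,4-dihydro-2H-chromen-4-yl]-3,4,5-trihydroxyphenyl}-2,3-dihydro-4H-chromen-4-one | O=C1c2ccc(O)cc2O[C@H](c2cc(O)c(O)c(O)c2[C@@H]2c3ccc(O)cc3O[C@H](c3cc(O)c(O)c(O)c3)[C@H]2O)[C@H]1O | target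

## Step count and risks

Total steps: 5. Longest linear sequence: 5 (steps 1 to 5; compound 7 from step 3 feeds both step 4 and step 5).

Steps most likely to fail:

Step 2 (the new epoxidation–cyclisation). The phenol-anchored binding mode may give low ee, the Lewis acid may instead close 4 to the racemic flavanone, and an SN1-type epoxide opening would erode the trans ratio and the ee. The fallback is known chemistry; it sets out from 4 and comes back at 6. Chalcone 4 is O-alkylated at the 2'-hydroxyl (MOMCl, NaH, DMF, 0 °C) to give the 2'-O-methoxymethyl chalcone F1. Juliá–Colonna epoxidation (poly-L-leucine, urea–H2O2, DBU, THF, rt) then gives the (αR,βS)-epoxy ketone F2. HCl in MeOH–THF at 45 °C cleaves the acetal, and the freed phenol opens the epoxide at the benzylic carbon with inversion to give 6, which is recrystallised to raise the ee.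

Step 5 (the coupling). Diol 8 can self-condense through its own nucleophilic rings (C6 and C8 of ring A, and its own pyrogallol ring B) faster than the hindered C2' of 7 reacts, and the 4β epimer will accompany the product. The fallback sets out from 6 (with 7 as nucleophile) and comes back at 10. NaBH4 (THF–EtOH, 0 °C) reduces 6 to the tetra-O-benzyl flavan-3,4-diol F3, whose rings A and B are benzyl ethers and therefore poorer, more hindered nucleophiles. BF3·OEt2 in dry dioxane at rt ionises F3 in the presence of 7 (4 equiv) and gives the upper-unit tetra-O-benzyl biflavonoid F4. H2 over Pd/C (EtOAc–MeOH) then removes the four benzyl groups to give 10.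

Step 4 (the reduction). In basic borohydride the 7-phenoxide turns the C4 carbonyl into a vinylogous carboxylate, so the reduction may stall, and the free diol is acid-labile on work-up. The fallback sets out from 7 and comes back at 8. TBSCl and imidazole (DMF, 0 °C) convert 7 into the 7,3',4',5'-tetra-O-TBS ether F5. NaBH4 (THF–MeOH, −20 °C) reduces the now undeactivated ketone to the tetra-O-TBS flavan-3,4-diol F6. Buffered fluoride (TBAF/AcOH 1:1, THF, 0 °C) then frees 8 under near-neutral conditions.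

## Further compounds

F1 | step 2 | (E)-1-[4-(benzyloxy)-2-(methoxymethoxy)phenyl]-3-[3,4,5-tris(benzyloxy)phenyl]prop-2-en-1-one | COCOc1cc(OCc2ccccc2)ccc1C(=O)/C=C/c1cc(OCc2ccccc2)c(OCc2ccccc2)c(OCc2ccccc2)c1
F2 | step 2 | [4-(benzyloxy)-2-(methoxymethoxy)phenyl]{(2R,3S)-3-[3,4,5-tris(benzyloxy)phenyl]oxiran-2-yl}methanone | COCOc1cc(OCc2ccccc2)ccc1C(=O)[C@@H]1O[C@H]1c1cc(OCc2ccccc2)c(OCc2ccccc2)c(OCc2ccccc2)c1
F3 | step 5 | (2R,3S,4R)-7-(benzyloxy)-2-[3,4,5-tris(benzyloxy)phenyl]-3,4-dihydro-2H-chromene-3,4-diol | O[C@@H]1c2ccc(OCc3ccccc3)cc2O[C@H](c2cc(OCc3ccccc3)c(OCc3ccccc3)c(OCc3ccccc3)c2)[C@H]1O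
F4 | step 5 | (2R,3R)-2-{2-[(2R,3S,4S)-7-(benzyloxy)-3-hydroxy-2-[3,4,5-tris(benzyloxy)phenyl]-3,4-dihydro-2H-chromen-4-yl]-3,4,5-trihydroxyphenyl}-3,7-dihydroxy-2,3-dihydro-4H-chromen-4-one | O=C1c2ccc(O)cc2O[C@H](c2cc(O)c(O)c(O)c2[C@@H]2c3ccc(OCc4ccccc4)cc3O[C@H](c3cc(OCc4ccccc4)c(OCc4ccccc4)c(OCc4ccccc4)c3)[C@H]2O)[C@H]1O
F5 | step 4 | (2R,3R)-7-[(tert-butyldimethylsilyl)oxy]-3-hydroxy-2-{3,4,5-tris[(tert-butyldimethylsilyl)oxy]phenyl}-2,3-dihydro-4H-chromen-4-one | O=C1c2ccc(O[Si](C)(C)C(C)(C)C)cc2O[C@H](c2cc(O[Si](C)(C)C(C)(C)C)c(O[Si](C)(C)C(C)(C)C)c(O[Si](C)(C)C(C)(C)C)c2)[C@H]1O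
F6 | step 4 | (2R,3S,4R)-7-[(tert-butyldimethylsilyl)oxy]-2-{3,4,5-tris[(tert-butyldimethylsilyl)oxy]phenyl}-3,4-dihydro-2H-chromene-3,4-diol | O[C@@H]1c2ccc(O[Si](C)(C)C(C)(C)C)cc2O[C@H](c2cc(O[Si](C)(C)C(C)(C)C)c(O[Si](C)(C)C(C)(C)C)c(O[Si](C)(C)C(C)(C)C)c2)[C@H]1O
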